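**Plan**

- Numbering: guaiacyl unit C7–C9, syringyl unit C7'–C9', glycerol unit C7''–C9''. Ring A = O/C7/C8/C8'/C9' and ring B = O/C7'/C8'/C8/C9, cis-fused as a 3,7-dioxabicyclo[3.3.0]octane with the guaiacyl group exo and the syringyl group endo.
- Retrosynthetic cuts: C7''–C8'' (aldol) and O4'–C8'' (phenol alkylation) remove the side chain; then C9'–O (ring A ether, taken back to a γ-lactone), C7'–C8' (ring B, the strategic bond), C9–O, C8–C8' and C7–C8.
- Forward: ring A arises first as a γ-butyrolactone (C9' as C=O) by radical cyclisation/cyclopropanation of an acetoacetate and opening of the cyclopropane by the syringyl methanol. Ring B is then closed by carbenoid insertion of C8' into the C7'–H bond; the lactone is reduced and re-closed to the ether, and the glycerol chain is attached last.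
- Enabling feature: in the α-diazo lactone the C7'–H bond, activated by the ether oxygen of ring B and the electron-rich syringyl ring, lies 1,5 to C8' (α to the ring-A carbonyl C9') on the face fixed by C8. Five-membered closure is therefore cis-fused and should be kinetically endo.
- Stereochemistry: C7 from a lipase resolution; C8 from C7 (trans-selective 5-exo radical closure); C8' and C7' in the key step (substrate control); C7''/C8'' from an Evans syn aldol with the (S)-4-benzyl auxiliary.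

Key step: step 8

Remark: the SMILES is read as (7R,8S,7'S,8'S) in the furofuran (guaiacyl exo, syringyl endo) and threo-(7''R,8''R) in the glycerol unit; all structures are drawn for this isomer.

**Route**

Step 1
Reactants: 1 vanillin (4-hydroxy-3-methoxybenzaldehyde)
Product: 2 3-methoxy-4-(triisopropylsilyloxy)benzaldehyde
Conditions: TIPSCl, imidazole, DMF, rt
Reagents that add atoms: triisopropylsilyl chloride, CC(C)[Si](Cl)(C(C)C)C(C)C
Why: Imidazole-promoted silylation of the phenol gives an aryl silyl ether that should survive base, hydride and carbenoid steps and is removed by fluoride at the end; no stereocentre is formed.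

Step 2
Reactants: 2 3-methoxy-4-(triisopropylsilyloxy)benzaldehyde
Product: 3 racemic 1-[3-methoxy-4-(triisopropylsilyloxy)phenyl]prop-2-en-1-ol
Conditions: CH2=CHMgBr, THF, −78 to 0 °C; then H2O
Reagents that add atoms: vinylmagnesium bromide, C=C[Mg]Br
Why: Grignard 1,2-addition to the aldehyde forms the C7–C8 bond; C7 is formed racemic and is resolved in step 3.

Step 3
Reactants: 3 racemic 1-[3-methoxy-4-(triisopropylsilyloxy)phenyl]prop-2-en-1-ol
Product: 4 (R)-1-[3-methoxy-4-(triisopropylsilyloxy)phenyl]prop-2-en-1-yl 3-oxobutanoate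
Conditions: immobilised Candida antarctica lipase B (Novozym 435), methyl acetoacetate, toluene, 5 Å MS, 40 °C, stopped near half conversion
Reagents that add atoms: methyl acetoacetate, COC(=O)CC(C)=O
Why: Lipase-catalysed kinetic resolution by transesterification: the enzyme should acylate the enantiomer that places the aryl group in its large pocket and the vinyl group in its medium pocket, the (R)-alcohol, so C7 is obtained (R) directly as the acetoacetate while the (S)-alcohol stays behind.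

Step 4
Reactants: 4 (R)-1-[3-methoxy-4-(triisopropylsilyloxy)phenyl]prop-2-en-1-yl 3-oxobutanoate
Product: 5 (1S,4R,5R)-1-acetyl-4-[3-methoxy-4-(triisopropylsilyloxy)phenyl]-3-oxabicyclo[3.1.0]hexan-2-one
Conditions: Mn(OAc)3·2H2O (2.2 equiv), Cu(OAc)2·H2O (0.2 equiv), KOAc, AcOH, rt to 40 °C
Reagents that add atoms: none
Why: Oxidative free-radical cyclisation mediated by trivalent manganese: the acetoacetate radical closes 5-exo-trig onto the vinyl group through a chair-like transition state with the aryl group pseudo-equatorial, so the radical carbon C9 ends up trans to the aryl group on C7 (C8 set by C7), and after oxidation by Cu(OAc)2 it is captured by the β-dicarbonyl carbon to give the necessarily cis-fused cyclopropane.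

Step 5
Reactants: 6 4-(hydroxymethyl)-2,6-dimethoxyphenol (syringyl alcohol)
Product: 7 [4-(allyloxy)-3,5-dimethoxyphenyl]methanol
Conditions: allyl bromide, K2CO3, acetone, reflux
Reagents that add atoms: allyl bromide, C=CCBr
Why: Williamson etherification is selective for the phenoxide over the benzylic alcohol, and the allyl ether masks the phenol that later carries the side chain and can be removed under neutral conditions.

Step 6
Reactants: 5 (1S,4R,5R)-1-acetyl-4-[3-methoxy-4-(triisopropylsilyloxy)phenyl]-3-oxabicyclo[3.1.0]hexan-2-one; 7 [4-(allyloxy)-3,5-dimethoxyphenyl]methanol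
Product: 8 (4S,5R)-3-acetyl-4-({[4-(allyloxy)-3,5-dimethoxyphenyl]methoxy}methyl)-5-[3-methoxy-4-(triisopropylsilyloxy)phenyl]dihydrofuran-2(3H)-one (C3 epimers)
Conditions: 7 (2 equiv), Sc(OTf)3 (10 mol %), CH2Cl2, rt
Reagents that add atoms: none
Why: Lewis-acid-catalysed homo-conjugate (homo-Michael) opening of the doubly acceptor-activated cyclopropane: the alcohol attacks the unsubstituted methylene carbon C9 in an SN2 manner and breaks the C9–C8' bond, so C7 and C8 are untouched and stay trans, while C8' becomes an epimerisable β-dicarbonyl centre that is erased in step 7.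

Step 7
Reactants: 8 (4S,5R)-3-acetyl-4-({[4-(allyloxy)-3,5-dimethoxyphenyl]methoxy}methyl)-5-[3-methoxy-4-(triisopropylsilyloxy)phenyl]dihydrofuran-2(3H)-one
Product: 9 (4S,5R)-4-({[4-(allyloxy)-3,5-dimethoxyphenyl]methoxy}methyl)-3-diazo-5-[3-methoxy-4-(triisopropylsilyloxy)phenyl]dihydrofuran-2(3H)-one
Conditions: p-ABSA, Et3N, MeCN, 0 °C to rt
Reagents that add atoms: 4-acetamidobenzenesulfonyl azide (p-ABSA), CC(=O)Nc1ccc(cc1)S(=O)(=O)N=[N+]=[N-]
Why: Regitz deacylative diazo transfer: the β-keto lactone enolate adds to the sulfonyl azide and the adduct fragments with loss of the acetyl group as the N-acetylsulfonamide, leaving the α-diazo lactone without touching C7 and C8.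

Step 8
Reactants: 9 (4S,5R)-4-({[4-(allyloxy)-3,5-dimethoxyphenyl]methoxy}methyl)-3-diazo-5-[3-methoxy-4-(triisopropylsilyloxy)phenyl]dihydrofuran-2(3H)-one
Product: 10 (1R,2S,5S,6R)-2-[4-(allyloxy)-3,5-dimethoxyphenyl]-6-[3-methoxy-4-(triisopropylsilyloxy)phenyl]-3,7-dioxabicyclo[3.3.0]octan-8-one (2-endo,6-exo)
Conditions: Rh2(OAc)4 (2 mol %), CH2Cl2 (0.01 M, slow addition of 9), rt
Reagents that add atoms: none
Why: Rh2(OAc)4 decomposes the diazo lactone to an electrophilic dirhodium carbenoid at C8', and this carbon inserts into the C7'–H bond through a concerted, hydride-transfer-like three-centre transition state in which the C–C and C–H bonds form as the metal leaves, C7 and C8 staying untouched. The closest known reaction type is the dirhodium-catalysed 1,5 C–H insertion of α-diazo-γ-butyrolactones into benzylic ether C–H bonds, which is known to give endo,exo-2,6-diaryl furofuranones. Ring B (C8'–C8–C9–O–C7') closes as a five-membered ring by 1,5-insertion through a chair-like six-centre array made of Rh=C8', H–C7' and the C8–C9–O tether. C8' is controlled by the tether, because the arm on C8 can deliver C7' only to its own face of the lactone, so the ring fusion must be cis. C7' is controlled by the orientation of its aryl group in that array, which should turn away from the acetate wall of the dirhodium core and towards the concave side, giving the endo aryl group as the kinetic product although the exo isomer is the more stable one. The step needs site selectivity for this C–H bond over the allyl C=C bond, the arene rings and the other ether C–H bonds, and this is secured by the double activation of C7'–H (ether oxygen and electron-rich arene), by the preference for five-membered closure and by high dilution.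

Step 9
Reactants: 10 (1R,2S,5S,6R)-2-[4-(allyloxy)-3,5-dimethoxyphenyl]-6-[3-methoxy-4-(triisopropylsilyloxy)phenyl]-3,7-dioxabicyclo[3.3.0]octan-8-one
Product: 11 (2S,3S,4S)-2-[4-(allyloxy)-3,5-dimethoxyphenyl]-3-(hydroxymethyl)-4-{(R)-hydroxy[3-methoxy-4-(triisopropylsilyloxy)phenyl]methyl}tetrahydrofuran
Conditions: LiAlH4, THF, 0 °C; then H2O
Reagents that add atoms: none
Why: Hydride reduction of the γ-lactone to the 1,4-diol proceeds under non-acidic conditions, so the acid-labile endo benzylic ether and all four stereocentres should be preserved.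

Step 10
Reactants: 11 (2S,3S,4S)-2-[4-(allyloxy)-3,5-dimethoxyphenyl]-3-(hydroxymethyl)-4-{(R)-hydroxy[3-methoxy-4-(triisopropylsilyloxy)phenyl]methyl}tetrahydrofuran
Product: 13 (1S,2S,5S,6R)-2-[4-(allyloxy)-3,5-dimethoxyphenyl]-6-[3-methoxy-4-(triisopropylsilyloxy)phenyl]-3,7-dioxabicyclo[3.3.0]octane, via primary mesylate 12 (not isolated)
Conditions: MsCl (1.1 equiv), pyridine, CH2Cl2, 0 °C to rt
Reagents that add atoms: none
Why: Selective mesylation of the primary hydroxyl followed by intramolecular Williamson-type 5-exo-tet displacement by the benzylic hydroxyl closes ring A at C9', with retention at C7 because no bond to a stereocentre is broken.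

Step 11
Reactants: 13 (1S,2S,5S,6R)-2-[4-(allyloxy)-3,5-dimethoxyphenyl]-6-[3-methoxy-4-(triisopropylsilyloxy)phenyl]-3,7-dioxabicyclo[3.3.0]octane
Product: 14 4-{(1S,2S,5S,6R)-6-[3-methoxy-4-(triisopropylsilyloxy)phenyl]-3,7-dioxabicyclo[3.3.0]oct-2-yl}-2,6-dimethoxyphenol
Conditions: Pd(PPh3)4 (5 mol %), morpholine, THF, rt
Reagents that add atoms: none
Why: Tsuji–Trost-type deallylation: the zerovalent palladium catalyst adds oxidatively to the allyl aryl ether and morpholine captures the π-allyl complex, freeing the phenol under neutral conditions that should neither epimerise the endo aryl centre nor cleave the silyl ether.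

Step 12
Reactants: 14 4-{(1S,2S,5S,6R)-6-[3-methoxy-4-(triisopropylsilyloxy)phenyl]-3,7-dioxabicyclo[3.3.0]oct-2-yl}-2,6-dimethoxyphenol; 15 (S)-4-benzyl-3-(chloroacetyl)oxazolidin-2-one
Product: 16 (S)-4-benzyl-3-[2-(4-{(1S,2S,5S,6R)-6-[3-methoxy-4-(triisopropylsilyloxy)phenyl]-3,7-dioxabicyclo[3.3.0]oct-2-yl}-2,6-dimethoxyphenoxy)acetyl]oxazolidin-2-one
Conditions: K2CO3, MeCN, 40 °C
Reagents that add atoms: none
Why: Williamson alkylation: the phenoxide displaces chloride from the α-halo imide (SN2 accelerated by the adjacent carbonyl), which forms the O4'–C8'' bond and installs the chiral auxiliary in one operation; no stereocentre is formed.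

Step 13
Reactants: 17 syringaldehyde (4-hydroxy-3,5-dimethoxybenzaldehyde)
Product: 18 4-(tert-butyldimethylsilyloxy)-3,5-dimethoxybenzaldehyde
Conditions: TBSCl, imidazole, DMF, rt
Reagents that add atoms: tert-butyldimethylsilyl chloride, CC(C)(C)[Si](C)(C)Cl
Why: Imidazole-promoted silylation protects the phenol for the boron aldol step and is removed together with the other silyl ether at the end; no stereocentre is formed.

Step 14
Reactants: 16 (S)-4-benzyl-3-[2-(4-{(1S,2S,5S,6R)-6-[3-methoxy-4-(triisopropylsilyloxy)phenyl]-3,7-dioxabicyclo[3.3.0]oct-2-yl}-2,6-dimethoxyphenoxy)acetyl]oxazolidin-2-one; 18 4-(tert-butyldimethylsilyloxy)-3,5-dimethoxybenzaldehyde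
Product: 21 (S)-4-benzyl-3-[(2S,3R)-3-[4-(tert-butyldimethylsilyloxy)-3,5-dimethoxyphenyl]-3-hydroxy-2-(4-{(1S,2S,5S,6R)-6-[3-methoxy-4-(triisopropylsilyloxy)phenyl]-3,7-dioxabicyclo[3.3.0]oct-2-yl}-2,6-dimethoxyphenoxy)propanoyl]oxazolidin-2-one, via Z-boron enolate 19 (not isolated), via boron aldolate 20 (not isolated)
Conditions: Bu2BOTf, iPr2NEt, CH2Cl2, −78 to 0 °C; 18, −78 to 0 °C; pH 7 buffer, MeOH, H2O2
Reagents that add atoms: none
Why: Evans syn aldol: the (Z)-dibutylboron enolate of the aryloxyacetyl imide should react with the aldehyde through a closed chair transition state on the enolate face remote from the benzyl group of the (S)-auxiliary, giving the 2,3-syn (2S,3R) adduct, which is the threo (7''R,8''R) arrangement after reduction.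

Step 15
Reactants: 21 (S)-4-benzyl-3-[(2S,3R)-3-[4-(tert-butyldimethylsilyloxy)-3,5-dimethoxyphenyl]-3-hydroxy-2-(4-{(1S,2S,5S,6R)-6-[3-methoxy-4-(triisopropylsilyloxy)phenyl]-3,7-dioxabicyclo[3.3.0]oct-2-yl}-2,6-dimethoxyphenoxy)propanoyl]oxazolidin-2-one
Product: 22 (1R,2R)-1-[4-(tert-butyldimethylsilyloxy)-3,5-dimethoxyphenyl]-2-(4-{(1S,2S,5S,6R)-6-[3-methoxy-4-(triisopropylsilyloxy)phenyl]-3,7-dioxabicyclo[3.3.0]oct-2-yl}-2,6-dimethoxyphenoxy)propane-1,3-diol
Conditions: LiBH4, MeOH (1 equiv), THF, 0 °C; then H2O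
Reagents that add atoms: none
Why: Chemoselective reductive cleavage of the N-acyl oxazolidinone gives the primary alcohol C9'' and releases the auxiliary without touching C7'' and C8''.

Step 16
Reactants: 22 (1R,2R)-1-[4-(tert-butyldimethylsilyloxy)-3,5-dimethoxyphenyl]-2-(4-{(1S,2S,5S,6R)-6-[3-methoxy-4-(triisopropylsilyloxy)phenyl]-3,7-dioxabicyclo[3.3.0]oct-2-yl}-2,6-dimethoxyphenoxy)propane-1,3-diol
Product: 23 (1R,2R)-1-(4-hydroxy-3,5-dimethoxyphenyl)-2-{4-[(1S,2S,5S,6R)-6-(4-hydroxy-3-methoxyphenyl)-3,7-dioxabicyclo[3.3.0]oct-2-yl]-2,6-dimethoxyphenoxy}propane-1,3-diol (target)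
Conditions: TBAF, AcOH, THF, 0 °C
Reagents that add atoms: none
Why: Fluoride cleavage of both aryl silyl ethers under buffered, non-acidic conditions should free the two phenols without epimerising the endo aryl centre or ionising the benzylic alcohol.

**Compound list**

1 | vanillin (4-hydroxy-3-methoxybenzaldehyde) | COc1cc(C=O)ccc1O | starting material
2 | 3-methoxy-4-(triisopropylsilyloxy)benzaldehyde | COc1cc(ccc1O[Si](C(C)C)(C(C)C)C(C)C)C=O | intermediate
3 | racemic 1-[3-methoxy-4-(triisopropylsilyloxy)phenyl]prop-2-en-1-ol | COc1cc(ccc1O[Si](C(C)C)(C(C)C)C(C)C)C(O)C=C | intermediate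
4 | (R)-1-[3-methoxy-4-(triisopropylsilyloxy)phenyl]prop-2-en-1-yl 3-oxobutanoate | COc1cc(ccc1O[Si](C(C)C)(C(C)C)C(C)C)[C@@H](C=C)OC(=O)CC(C)=O | intermediate
5 | (1S,4R,5R)-1-acetyl-4-[3-methoxy-4-(triisopropylsilyloxy)phenyl]-3-oxabicyclo[3.1.0]hexan-2-one | COc1cc(ccc1O[Si](C(C)C)(C(C)C)C(C)C)[C@@H]2OC(=O)[C@]3(C(C)=O)[C@H]2C3 | intermediate
6 | 4-(hydroxymethyl)-2,6-dimethoxyphenol (syringyl alcohol) | COc1cc(CO)cc(OC)c1O | starting material
7 | [4-(allyloxy)-3,5-dimethoxyphenyl]methanol | COc1cc(CO)cc(OC)c1OCC=C | intermediate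
8 | (4S,5R)-3-acetyl-4-({[4-(allyloxy)-3,5-dimethoxyphenyl]methoxy}methyl)-5-[3-methoxy-4-(triisopropylsilyloxy)phenyl]dihydrofuran-2(3H)-one, C3 left undefined (epimers) | COc1cc(ccc1O[Si](C(C)C)(C(C)C)C(C)C)[C@@H]2OC(=O)C(C(C)=O)[C@H]2COCc3cc(OC)c(OCC=C)c(OC)c3 | intermediate
9 | (4S,5R)-4-({[4-(allyloxy)-3,5-dimethoxyphenyl]methoxy}methyl)-3-diazo-5-[3-methoxy-4-(triisopropylsilyloxy)phenyl]dihydrofuran-2(3H)-one | COc1cc(ccc1O[Si](C(C)C)(C(C)C)C(C)C)[C@@H]2OC(=O)C(=[N+]=[N-])[C@H]2COCc3cc(OC)c(OCC=C)c(OC)c3 | intermediate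
10 | (1R,2S,5S,6R)-2-[4-(allyloxy)-3,5-dimethoxyphenyl]-6-[3-methoxy-4-(triisopropylsilyloxy)phenyl]-3,7-dioxabicyclo[3.3.0]octan-8-one | COc1cc(ccc1O[Si](C(C)C)(C(C)C)C(C)C)[C@@H]2OC(=O)[C@@H]3[C@H]2CO[C@@H]3c4cc(OC)c(OCC=C)c(OC)c4 | intermediate
11 | (2S,3S,4S)-2-[4-(allyloxy)-3,5-dimethoxyphenyl]-3-(hydroxymethyl)-4-{(R)-hydroxy[3-methoxy-4-(triisopropylsilyloxy)phenyl]methyl}tetrahydrofuran | COc1cc(ccc1O[Si](C(C)C)(C(C)C)C(C)C)[C@H](O)[C@@H]2CO[C@H](c3cc(OC)c(OCC=C)c(OC)c3)[C@@H]2CO | intermediate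
12 | primary methanesulfonate of 11 (mesyloxymethyl on C3 of the tetrahydrofuran) | COc1cc(ccc1O[Si](C(C)C)(C(C)C)C(C)C)[C@H](O)[C@@H]2CO[C@H](c3cc(OC)c(OCC=C)c(OC)c3)[C@@H]2COS(C)(=O)=O | intermediate (not isolated)
13 | (1S,2S,5S,6R)-2-[4-(allyloxy)-3,5-dimethoxyphenyl]-6-[3-methoxy-4-(triisopropylsilyloxy)phenyl]-3,7-dioxabicyclo[3.3.0]octane | COc1cc(ccc1O[Si](C(C)C)(C(C)C)C(C)C)[C@@H]2OC[C@@H]3[C@H]2CO[C@@H]3c4cc(OC)c(OCC=C)c(OC)c4 | intermediate
14 | 4-{(1S,2S,5S,6R)-6-[3-methoxy-4-(triisopropylsilyloxy)phenyl]-3,7-dioxabicyclo[3.3.0]oct-2-yl}-2,6-dimethoxyphenol | COc1cc(ccc1O[Si](C(C)C)(C(C)C)C(C)C)[C@@H]2OC[C@@H]3[C@H]2CO[C@@H]3c4cc(OC)c(O)c(OC)c4 | intermediate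
15 | (S)-4-benzyl-3-(chloroacetyl)oxazolidin-2-one | O=C1OC[C@H](Cc2ccccc2)N1C(=O)CCl | starting material
16 | (S)-4-benzyl-3-[2-(4-{(1S,2S,5S,6R)-6-[3-methoxy-4-(triisopropylsilyloxy)phenyl]-3,7-dioxabicyclo[3.3.0]oct-2-yl}-2,6-dimethoxyphenoxy)acetyl]oxazolidin-2-one | COc1cc(ccc1O[Si](C(C)C)(C(C)C)C(C)C)[C@@H]2OC[C@@H]3[C@H]2CO[C@@H]3c4cc(OC)c(OCC(=O)N5[C@@H](Cc6ccccc6)COC5=O)c(OC)c4 | intermediate
17 | syringaldehyde (4-hydroxy-3,5-dimethoxybenzaldehyde) | COc1cc(C=O)cc(OC)c1O | starting material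
18 | 4-(tert-butyldimethylsilyloxy)-3,5-dimethoxybenzaldehyde | COc1cc(C=O)cc(OC)c1O[Si](C)(C)C(C)(C)C | intermediate
19 | (Z)-dibutylboron enolate of 16 | COc1cc(ccc1O[Si](C(C)C)(C(C)C)C(C)C)[C@@H]2OC[C@@H]3[C@H]2CO[C@@H]3c4cc(OC)c(O/C=C(\OB(CCCC)CCCC)N5[C@@H](Cc6ccccc6)COC5=O)c(OC)c4 | intermediate (not isolated)
20 | dibutylboron aldolate of 21 (O-dibutylboryl on C7'') | COc1cc(ccc1O[Si](C(C)C)(C(C)C)C(C)C)[C@@H]2OC[C@@H]3[C@H]2CO[C@@H]3c4cc(OC)c(O[C@H](C(=O)N5[C@@H](Cc6ccccc6)COC5=O)[C@H](OB(CCCC)CCCC)c7cc(OC)c(O[Si](C)(C)C(C)(C)C)c(OC)c7)c(OC)c4 | intermediate (not isolated)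
21 | (S)-4-benzyl-3-[(2S,3R)-3-[4-(tert-butyldimethylsilyloxy)-3,5-dimethoxyphenyl]-3-hydroxy-2-(4-{(1S,2S,5S,6R)-6-[3-methoxy-4-(triisopropylsilyloxy)phenyl]-3,7-dioxabicyclo[3.3.0]oct-2-yl}-2,6-dimethoxyphenoxy)propanoyl]oxazolidin-2-one | COc1cc(ccc1O[Si](C(C)C)(C(C)C)C(C)C)[C@@H]2OC[C@@H]3[C@H]2CO[C@@H]3c4cc(OC)c(O[C@H](C(=O)N5[C@@H](Cc6ccccc6)COC5=O)[C@H](O)c7cc(OC)c(O[Si](C)(C)C(C)(C)C)c(OC)c7)c(OC)c4 | intermediate
22 | (1R,2R)-1-[4-(tert-butyldimethylsilyloxy)-3,5-dimethoxyphenyl]-2-(4-{(1S,2S,5S,6R)-6-[3-methoxy-4-(triisopropylsilyloxy)phenyl]-3,7-dioxabicyclo[3.3.0]oct-2-yl}-2,6-dimethoxyphenoxy)propane-1,3-diol | COc1cc(ccc1O[Si](C(C)C)(C(C)C)C(C)C)[C@@H]2OC[C@@H]3[C@H]2CO[C@@H]3c4cc(OC)c(O[C@H](CO)[C@H](O)c5cc(OC)c(O[Si](C)(C)C(C)(C)C)c(OC)c5)c(OC)c4 | intermediate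
23 | (1R,2R)-1-(4-hydroxy-3,5-dimethoxyphenyl)-2-{4-[(1S,2S,5S,6R)-6-(4-hydroxy-3-methoxyphenyl)-3,7-dioxabicyclo[3.3.0]oct-2-yl]-2,6-dimethoxyphenoxy}propane-1,3-diol | COc1cc(ccc1O)[C@@H]2OC[C@@H]3[C@H]2CO[C@@H]3c4cc(OC)c(O[C@H](CO)[C@H](O)c5cc(OC)c(O)c(OC)c5)c(OC)c4 | target

**Step count and risks**

Total steps: 16. Longest linear sequence: 14 steps (steps 1–4, 6–12, 14–16, from vanillin).

Step 8 (C–H insertion). The endo preference at C7' may erode, or part of the carbenoid may be intercepted by the remote allyl ether, leaving an epimer mixture. The fallback sets out from 9: the insertion is run as planned and the whole furofuranone fraction, which then also holds the 2-exo epimer (1R,2R,5S,6R)-furofuranone F1, is oxidised at C7'–H with DDQ in CH2Cl2/pH 7 buffer to the hemiketal F2. The lactone-bound C7–H is deactivated by its acyloxy oxygen and should not react. Et3SiH, BF3·OEt2, CH2Cl2, −78 °C then reduces the bicyclic oxocarbenium ion by hydride delivery to its convex face, which places the aryl group endo and comes back to 10. Stereocontrol at C7' thus moves from the insertion transition state to an ionic hydrogenation.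

Step 4 (oxidative cyclopropanation). The electron-rich ester is both benzylic and allylic and may ionise in acetic acid, which would cost enantiopurity by racemisation or allylic transposition; over-oxidation would cost material. The fallback sets out from 4: diazo transfer (p-ABSA, Et3N, MeCN) gives the diazoacetoacetate F3, and Cu(acac)2 (cat.), toluene, 90 °C closes the cyclopropane by intramolecular carbenoid addition to the vinyl group under neutral conditions, coming back to 5.

Step 12 (phenol alkylation with the chloroacetyl imide). Acyl transfer from the imide to the hindered 2,6-dimethoxyphenoxide, with loss of the auxiliary, may outrun O-alkylation. The fallback sets out from 14: alkylation with allyl bromoacetate (K2CO3, acetone) gives the allyl ester F4; Pd(PPh3)4 and morpholine free the aryloxyacetic acid F5; PivCl, Et3N, THF, −20 °C gives the mixed pivalic anhydride F6, which acylates lithiated (S)-4-benzyloxazolidin-2-one and comes back to 16.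

**Further compounds**

F1 | step 8 | (1R,2R,5S,6R)-2-[4-(allyloxy)-3,5-dimethoxyphenyl]-6-[3-methoxy-4-(triisopropylsilyloxy)phenyl]-3,7-dioxabicyclo[3.3.0]octan-8-one (2-exo epimer of 10) | COc1cc(ccc1O[Si](C(C)C)(C(C)C)C(C)C)[C@@H]2OC(=O)[C@@H]3[C@H]2CO[C@H]3c4cc(OC)c(OCC=C)c(OC)c4
F2 | step 8 | (1R,5S,6R)-2-[4-(allyloxy)-3,5-dimethoxyphenyl]-2-hydroxy-6-[3-methoxy-4-(triisopropylsilyloxy)phenyl]-3,7-dioxabicyclo[3.3.0]octan-8-one (hemiketal, C2 undefined) | COc1cc(ccc1O[Si](C(C)C)(C(C)C)C(C)C)[C@@H]2OC(=O)[C@@H]3[C@H]2COC3(O)c4cc(OC)c(OCC=C)c(OC)c4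
F3 | step 4 | (R)-1-[3-methoxy-4-(triisopropylsilyloxy)phenyl]prop-2-en-1-yl 2-diazo-3-oxobutanoate | COc1cc(ccc1O[Si](C(C)C)(C(C)C)C(C)C)[C@@H](C=C)OC(=O)C(=[N+]=[N-])C(C)=O
F4 | step 12 | allyl 2-(4-{(1S,2S,5S,6R)-6-[3-methoxy-4-(triisopropylsilyloxy)phenyl]-3,7-dioxabicyclo[3.3.0]oct-2-yl}-2,6-dimethoxyphenoxy)acetate | COc1cc(ccc1O[Si](C(C)C)(C(C)C)C(C)C)[C@@H]2OC[C@@H]3[C@H]2CO[C@@H]3c4cc(OC)c(OCC(=O)OCC=C)c(OC)c4
F5 | step 12 | 2-(4-{(1S,2S,5S,6R)-6-[3-methoxy-4-(triisopropylsilyloxy)phenyl]-3,7-dioxabicyclo[3.3.0]oct-2-yl}-2,6-dimethoxyphenoxy)acetic acid | COc1cc(ccc1O[Si](C(C)C)(C(C)C)C(C)C)[C@@H]2OC[C@@H]3[C@H]2CO[C@@H]3c4cc(OC)c(OCC(=O)O)c(OC)c4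
F6 | step 12 | mixed anhydride of F5 with pivalic acid | COc1cc(ccc1O[Si](C(C)C)(C(C)C)C(C)C)[C@@H]2OC[C@@H]3[C@H]2CO[C@@H]3c4cc(OC)c(OCC(=O)OC(=O)C(C)(C)C)c(OC)c4
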